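**Plan**

1. The last cuts are the two aryl MOM ethers and the C2–acyl bond of ring A (acyl transfer onto a cyclic trione).
2. Ring A is cut at C5–C6 (Dieckmann) and C2–C3 (crossed Claisen), giving a 4-arylbutan-2-one and dimethyl 2,2-dimethylmalonate; the C5'–acyl bond of ring B is cut to an aryllithium and a Weinreb amide.
3. Ring B is cut at C6'–C1' and C2'–C3' into 3-methoxycyclobutenone and a siloxyalkyne. This works because ring B is a benzene oxygenated at C2', C4' and C6': the bridge-bearing C1' is flanked by two C–O carbons and has the C4' methoxy group para to it, so C1'/C2' map onto a polarised ynol ether and C3'–C6' onto the four cyclobutenone carbons.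
4. Forward order: the alkyne is made from ethyl levulinate and ring B is closed by benzannulation; the alkyne substituent already holds the bridge carbon and C6–C1–C2 of ring A as a ketal-masked butanone. Ring B is then butanoylated, ring A is built by Claisen/Dieckmann and butanoylated, and the phenols are freed.
5. Stereochemistry: the target has no stereocentre and no stereogenic double bond, so none has to be set.

Key step: step 4

Remark: ring A and its precursors are drawn as one enol tautomer each. Ring A is numbered C1 (carbonyl between the two substituted carbons), C2 (butanoyl-bearing), C3/C5 (oxygenated), C4 (CMe2), C6 (bridge-bearing); ring B is numbered C1' (bridge-bearing), C2'/C6' (OH), C3' (H), C4' (OMe), C5' (butanoyl).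

**Route**

Step 1
Reactants: 1 ethyl levulinate
Product: 2 ethyl 3-(2-methyl-1,3-dioxolan-2-yl)propanoate
Conditions: HOCH2CH2OH, p-TsOH·H2O (cat.), toluene, reflux, Dean–Stark
Reagents that add atoms: ethylene glycol, OCCO
Why: Acid-catalysed ketalisation with azeotropic removal of water masks the ketone, which the ester (unable to form a stable acetal) survives, so that only the ester meets the organolithium reagents of step 2.

Step 2
Reactants: 2 ethyl 3-(2-methyl-1,3-dioxolan-2-yl)propanoate; 3 dibromomethane
Product: 6 triisopropyl{[4-(2-methyl-1,3-dioxolan-2-yl)but-1-yn-1-yl]oxy}silane, via dibromo enolate 4 (not isolated), via lithium ynolate 5 (not isolated)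
Conditions: CH2Br2, lithium 2,2,6,6-tetramethylpiperidide (2.2 equiv), THF, −78 °C; n-BuLi, −78 → 0 °C; i-Pr3SiCl, −78 °C → rt
Reagents that add atoms: triisopropylsilyl chloride, CC(C)[Si](Cl)(C(C)C)C(C)C
Why: Kowalski ester homologation stopped at the ynolate stage: dibromomethyllithium adds to the ester, the derived dibromo enolate 4 undergoes bromine–lithium exchange and a carbenoid 1,2-shift of the alkyl group to ynolate 5, and the bulky silyl chloride captures 5 on oxygen, while the ketal is inert to the bases.

Step 3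
Reactants: 7 3-ethoxycyclobut-2-en-1-one
Product: 8 3-methoxycyclobut-2-en-1-one
Conditions: dry MeOH (solvent), camphorsulfonic acid (5 mol %), rt
Reagents that add atoms: methanol, CO
Why: Acid-catalysed alkoxy exchange of a vinylogous ester (conjugate addition of methanol at C3, then loss of ethanol), driven by methanol as solvent, installs the oxygen substituent that becomes the C4' methoxy group.

Step 4
Reactants: 8 3-methoxycyclobut-2-en-1-one; 6 triisopropyl{[4-(2-methyl-1,3-dioxolan-2-yl)but-1-yn-1-yl]oxy}silane
Product: 13 5-methoxy-2-[2-(2-methyl-1,3-dioxolan-2-yl)ethyl]-3-[(triisopropylsilyl)oxy]phenol, via vinylketene 9 (not isolated), via vinylcyclobutenone 10 (not isolated), via dienylketene 11 (not isolated), via cyclohexadienone 12 (not isolated)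
Conditions: toluene, 80 → 110 °C, sealed tube (8 in 1.3-fold excess)
Reagents that add atoms: none
Why: Heating 8 should trigger reversible 4π-electrocyclic ring opening to the methoxy-substituted vinylketene 9, whose electrophilic ketene carbon (future C6') is attacked by the nucleophilic, carbon-substituted terminus of ynol ether 6 in a regioselective [2+2] cycloaddition that gives 4-vinylcyclobutenone 10 (new bonds C6'–C1' and C2'–C3'). A second 4π opening of 10 leads to dienylketene 11, and ring B then closes by thermal disrotatory 6π-electrocyclisation between C5' and C6' to cyclohexadienone 12, which tautomerises to phenol 13. The closest known reaction type is the Danheiser benzannulation of cyclobutenones with triisopropylsiloxyalkynes. No stereocentre remains, because the sp3 carbon of 10 is lost on ring opening and the product is an achiral arene. The step needs the [2+2] regiochemistry that puts the chain-bearing C1' between the two oxygenated carbons and para to C4'–OMe; the polarisation of the siloxyalkyne (the oxygen lone pair makes the alkyl-bearing carbon nucleophilic) matched with the ketene carbonyl carbon as the only strongly electrophilic site secures it. The excess of volatile 8 is meant to compensate for vinylketene lost to dimerisation.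

Step 5
Reactants: 13 5-methoxy-2-[2-(2-methyl-1,3-dioxolan-2-yl)ethyl]-3-[(triisopropylsilyl)oxy]phenol
Product: 14 5-methoxy-2-[2-(2-methyl-1,3-dioxolan-2-yl)ethyl]benzene-1,3-diol
Conditions: Bu4NF (1.1 equiv), AcOH (1.1 equiv), THF, 0 °C → rt
Reagents that add atoms: none
Why: Fluoride-mediated cleavage of the aryl silyl ether, driven by the Si–F bond and buffered with acetic acid so that the ketal is untouched, gives a resorcinol in which C3' and C5' are equivalent by symmetry.

Step 6
Reactants: 14 5-methoxy-2-[2-(2-methyl-1,3-dioxolan-2-yl)ethyl]benzene-1,3-diol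
Product: 15 2-{2-[4-methoxy-2,6-bis(methoxymethoxy)phenyl]ethyl}-2-methyl-1,3-dioxolane
Conditions: MOMCl (3 equiv), i-Pr2NEt (4 equiv), CH2Cl2, 0 °C → rt
Reagents that add atoms: chloromethyl methyl ether, COCCl
Why: Double O-alkylation of the phenols with the reactive chloromethyl ether (Williamson-type etherification) gives acetal ethers that withstand the strong bases of steps 7, 9 and 10 and direct the metalation of step 7.

Step 7
Reactants: 15 2-{2-[4-methoxy-2,6-bis(methoxymethoxy)phenyl]ethyl}-2-methyl-1,3-dioxolane; 16 N-methoxy-N-methylbutanamide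
Product: 18 1-{6-methoxy-2,4-bis(methoxymethoxy)-3-[2-(2-methyl-1,3-dioxolan-2-yl)ethyl]phenyl}butan-1-one, via aryllithium 17 (not isolated)
Conditions: n-BuLi (1.2 equiv), THF, 0 °C; then 16, −78 → 0 °C; H2O
Reagents that add atoms: none
Why: Directed ortho-metalation: the two remaining ring hydrogens (C3' and C5', equivalent) each lie between an OMOM and an OMe group, so n-BuLi should give the single aryllithium 17, and the Weinreb amide acylates it through a chelated tetrahedral adduct that cannot add a second aryllithium.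

Step 8
Reactants: 18 1-{6-methoxy-2,4-bis(methoxymethoxy)-3-[2-(2-methyl-1,3-dioxolan-2-yl)ethyl]phenyl}butan-1-one
Product: 19 4-[3-butanoyl-4-methoxy-2,6-bis(methoxymethoxy)phenyl]butan-2-one
Conditions: pyridinium p-toluenesulfonate (cat.), acetone/H2O (10:1), 40 °C
Reagents that add atoms: water, O
Why: Mild acid-catalysed ketal hydrolysis in wet acetone is expected to cleave the dialkyl ketone dioxolane well before the aryl MOM ethers, and since both phenols stay capped the freed ketone cannot close to a chromanol.

Step 9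
Reactants: 19 4-[3-butanoyl-4-methoxy-2,6-bis(methoxymethoxy)phenyl]butan-2-one; 20 dimethyl 2,2-dimethylmalonate
Product: 22 methyl 7-[3-butanoyl-4-methoxy-2,6-bis(methoxymethoxy)phenyl]-2,2-dimethyl-3,5-dioxoheptanoate, via dilithium bis-enolate 21 (not isolated)
Conditions: LiN(i-Pr)2 (2.2 equiv), THF, −78 °C; then 20 (3 equiv), −78 → 0 °C; AcOH
Reagents that add atoms: none
Why: Crossed Claisen condensation: LiN(i-Pr)2 deprotonates the methyl ketone kinetically at CH3 and also enolises the ring-B ketone, the unhindered terminal enolate of 21 is acylated by the non-enolisable diester to form C2–C3, and the internal enolate, wedged between the OMe- and OMOM-bearing ring carbons and carrying an ethyl group, is too hindered to be acylated and only serves as the base that takes up the acidic diketone proton.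

Step 10
Reactants: 22 methyl 7-[3-butanoyl-4-methoxy-2,6-bis(methoxymethoxy)phenyl]-2,2-dimethyl-3,5-dioxoheptanoate
Product: 24 4-{[3-butanoyl-4-methoxy-2,6-bis(methoxymethoxy)phenyl]methyl}-5-hydroxy-2,2-dimethylcyclohex-4-ene-1,3-dione, via trilithium tris-enolate 23 (not isolated)
Conditions: LiN(i-Pr)2 (3.3 equiv), THF, −78 → 0 °C; AcOH
Reagents that add atoms: none
Why: Dieckmann-type intramolecular Claisen condensation of a diketone dianion (Hauser–Harris γ-carbanion chemistry, the third equivalent of base holding the ring-B ketone as its enolate): C6 attacks the ester carbonyl (future C5) in a 6-exo-trig closure helped by the gem-dimethyl group, and the enolised cyclic trione is the thermodynamic sink.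

Step 11
Reactants: 24 4-{[3-butanoyl-4-methoxy-2,6-bis(methoxymethoxy)phenyl]methyl}-5-hydroxy-2,2-dimethylcyclohex-4-ene-1,3-dione; 25 butanoic acid
Product: 27 2-butanoyl-6-{[3-butanoyl-4-methoxy-2,6-bis(methoxymethoxy)phenyl]methyl}-3,5-dihydroxy-4,4-dimethylcyclohexa-2,5-dien-1-one, via enol butanoate 26 (not isolated)
Conditions: N,N'-dicyclohexylcarbodiimide (1.2 equiv), 4-(dimethylamino)pyridine (0.3 equiv), CH2Cl2, rt
Reagents that add atoms: none
Why: Steglich O-acylation to enol ester 26 followed by DMAP-mediated acyl migration from oxygen to carbon, the standard C-acylation of cyclohexane-1,3-diones and syncarpic acid, places the butanoyl group on C2, the only unsubstituted enolisable ring carbon, where the product is held as a hydrogen-bonded enolised triketone.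

Step 12
Reactants: 27 2-butanoyl-6-{[3-butanoyl-4-methoxy-2,6-bis(methoxymethoxy)phenyl]methyl}-3,5-dihydroxy-4,4-dimethylcyclohexa-2,5-dien-1-one
Product: 28 2-butanoyl-6-[(3-butanoyl-2,6-dihydroxy-4-methoxyphenyl)methyl]-3,5-dihydroxy-4,4-dimethylcyclohexa-2,5-dien-1-one
Conditions: 3 M aq. HCl, MeOH/THF, 40 °C
Reagents that add atoms: none
Why: Acid-catalysed acetal cleavage removes both MOM groups at moderate temperature without touching the aryl methyl ether, the ketones or the methylene bridge, which is sensitive mainly to base.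

**Compound list**

1 | ethyl levulinate (ethyl 4-oxopentanoate) | CCOC(=O)CCC(C)=O | starting material
2 | ethyl 3-(2-methyl-1,3-dioxolan-2-yl)propanoate | CCOC(=O)CCC1(C)OCCO1 | intermediate
3 | dibromomethane | BrCBr | starting material
4 | lithium 1,1-dibromo-4-(2-methyl-1,3-dioxolan-2-yl)but-1-en-2-olate | [Li]OC(=C(Br)Br)CCC1(C)OCCO1 | intermediate (not isolated)
5 | lithium 4-(2-methyl-1,3-dioxolan-2-yl)but-1-yn-1-olate | [Li]OC#CCCC1(C)OCCO1 | intermediate (not isolated)
6 | triisopropyl{[4-(2-methyl-1,3-dioxolan-2-yl)but-1-yn-1-yl]oxy}silane | CC1(CCC#CO[Si](C(C)C)(C(C)C)C(C)C)OCCO1 | intermediate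
7 | 3-ethoxycyclobut-2-en-1-one | CCOC1=CC(=O)C1 | starting material
8 | 3-methoxycyclobut-2-en-1-one | COC1=CC(=O)C1 | intermediate
9 | 3-methoxybuta-1,3-dien-1-one | C=C(OC)C=C=O | intermediate (not isolated)
10 | 4-(1-methoxyethenyl)-2-[2-(2-methyl-1,3-dioxolan-2-yl)ethyl]-3-[(triisopropylsilyl)oxy]cyclobut-2-en-1-one (racemic) | C=C(OC)C1C(=O)C(CCC2(C)OCCO2)=C1O[Si](C(C)C)(C(C)C)C(C)C | intermediate (not isolated)
11 | (3E)-5-methoxy-2-[2-(2-methyl-1,3-dioxolan-2-yl)ethyl]-3-[(triisopropylsilyl)oxy]hexa-1,3,5-trien-1-one | C=C(OC)\C=C(O[Si](C(C)C)(C(C)C)C(C)C)/C(CCC1(C)OCCO1)=C=O | intermediate (not isolated)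
12 | 5-methoxy-2-[2-(2-methyl-1,3-dioxolan-2-yl)ethyl]-3-[(triisopropylsilyl)oxy]cyclohexa-2,4-dien-1-one | O=C1CC(OC)=CC(O[Si](C(C)C)(C(C)C)C(C)C)=C1CCC2(C)OCCO2 | intermediate (not isolated)
13 | 5-methoxy-2-[2-(2-methyl-1,3-dioxolan-2-yl)ethyl]-3-[(triisopropylsilyl)oxy]phenol | COc1cc(O)c(CCC2(C)OCCO2)c(O[Si](C(C)C)(C(C)C)C(C)C)c1 | intermediate
14 | 5-methoxy-2-[2-(2-methyl-1,3-dioxolan-2-yl)ethyl]benzene-1,3-diol | COc1cc(O)c(CCC2(C)OCCO2)c(O)c1 | intermediate
15 | 2-{2-[4-methoxy-2,6-bis(methoxymethoxy)phenyl]ethyl}-2-methyl-1,3-dioxolane | COCOc1cc(OC)cc(OCOC)c1CCC2(C)OCCO2 | intermediate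
16 | N-methoxy-N-methylbutanamide | CCCC(=O)N(C)OC | starting material
17 | {6-methoxy-2,4-bis(methoxymethoxy)-3-[2-(2-methyl-1,3-dioxolan-2-yl)ethyl]phenyl}lithium | [Li]c1c(OC)cc(OCOC)c(CCC2(C)OCCO2)c1OCOC | intermediate (not isolated)
18 | 1-{6-methoxy-2,4-bis(methoxymethoxy)-3-[2-(2-methyl-1,3-dioxolan-2-yl)ethyl]phenyl}butan-1-one | CCCC(=O)c1c(OC)cc(OCOC)c(CCC2(C)OCCO2)c1OCOC | intermediate
19 | 4-[3-butanoyl-4-methoxy-2,6-bis(methoxymethoxy)phenyl]butan-2-one | CCCC(=O)c1c(OC)cc(OCOC)c(CCC(C)=O)c1OCOC | intermediate
20 | dimethyl 2,2-dimethylmalonate | COC(=O)C(C)(C)C(=O)OC | starting material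
21 | dilithium bis-enolate of 19 (terminal enolate of the methyl ketone, internal enolate of the aryl ketone) | C=C(O[Li])CCc1c(OCOC)cc(OC)c(C(O[Li])=CCC)c1OCOC | intermediate (not isolated)
22 | methyl 7-[3-butanoyl-4-methoxy-2,6-bis(methoxymethoxy)phenyl]-2,2-dimethyl-3,5-dioxoheptanoate | COC(=O)C(C)(C)C(=O)CC(=O)CCc1c(OCOC)cc(OC)c(C(=O)CCC)c1OCOC | intermediate
23 | trilithium tris-enolate of 22 (diketone dianion plus aryl ketone enolate) | COC(=O)C(C)(C)C(O[Li])=CC(O[Li])=CCc1c(OCOC)cc(OC)c(C(O[Li])=CCC)c1OCOC | intermediate (not isolated)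
24 | 4-{[3-butanoyl-4-methoxy-2,6-bis(methoxymethoxy)phenyl]methyl}-5-hydroxy-2,2-dimethylcyclohex-4-ene-1,3-dione | CCCC(=O)c1c(OC)cc(OCOC)c(CC2=C(O)CC(=O)C(C)(C)C2=O)c1OCOC | intermediate
25 | butanoic acid | CCCC(=O)O | starting material
26 | 2-{[3-butanoyl-4-methoxy-2,6-bis(methoxymethoxy)phenyl]methyl}-4,4-dimethyl-3,5-dioxocyclohex-1-en-1-yl butanoate | CCCC(=O)OC1=C(Cc2c(OCOC)cc(OC)c(C(=O)CCC)c2OCOC)C(=O)C(C)(C)C(=O)C1 | intermediate (not isolated)
27 | 2-butanoyl-6-{[3-butanoyl-4-methoxy-2,6-bis(methoxymethoxy)phenyl]methyl}-3,5-dihydroxy-4,4-dimethylcyclohexa-2,5-dien-1-one | CCCC(=O)C1=C(O)C(C)(C)C(O)=C(Cc2c(OCOC)cc(OC)c(C(=O)CCC)c2OCOC)C1=O | intermediate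
28 | 2-butanoyl-6-[(3-butanoyl-2,6-dihydroxy-4-methoxyphenyl)methyl]-3,5-dihydroxy-4,4-dimethylcyclohexa-2,5-dien-1-one (CNP0191862.0) | CCCC(=O)C1=C(O)C(C)(C)C(O)=C(Cc2c(O)cc(OC)c(C(=O)CCC)c2O)C1=O | target

**Step count**

Total: 12 steps. Longest linear sequence: 11 steps (1, 2, 4–12, from ethyl levulinate); step 3 is a one-step branch.

**Steps most likely to fail**

Step 4. The alkoxy group at C3 stabilises cyclobutenone 8, so ring opening may only begin at temperatures where the vinylketene dimerises, acylates the phenol already formed, or the ynol ether degrades before cycloaddition. The fallback generates the same vinylketene 9 at room temperature by photochemical Wolff rearrangement (second-generation Danheiser benzannulation). It sets out from siloxyalkyne 6 and returns at phenol 13. Commercial 3,3-dimethoxybutan-2-one should lose methanol on heating with catalytic KHSO4 to give 3-methoxybut-3-en-2-one F1. Its lithium enolate (LiN(SiMe3)2, THF, −78 °C) would be trifluoroacetylated with 2,2,2-trifluoroethyl trifluoroacetate to 1,1,1-trifluoro-5-methoxyhex-5-ene-2,4-dione F2. Detrifluoroacetylative diazo transfer with methanesulfonyl azide (Et3N, H2O, MeCN) would then give 1-diazo-3-methoxybut-3-en-2-one F3. Irradiation of F3 with 6 in CH2Cl2 at room temperature, followed by brief warming to 80 °C to finish the later stages of the cascade, should deliver 13.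

Step 9. With both ketones enolised, proton shuffling between them may erode the kinetic regiochemistry at the methyl ketone, or the ring-B enolate may undergo slow acylation or aldol addition. The fallback builds and acylates ring A before ring B carries a ketone and butanoylates ring B last. It sets out from bis-MOM ether 15 and returns at target 28. Ketal hydrolysis of 15 (pyridinium p-toluenesulfonate, acetone/H2O) would give 4-[4-methoxy-2,6-bis(methoxymethoxy)phenyl]butan-2-one F4. Crossed Claisen condensation with 20 (LiN(i-Pr)2, THF) would give methyl 7-[4-methoxy-2,6-bis(methoxymethoxy)phenyl]-2,2-dimethyl-3,5-dioxoheptanoate F5. Dianion Dieckmann closure (LiN(i-Pr)2, 2.2 equiv) would give 5-hydroxy-4-{[4-methoxy-2,6-bis(methoxymethoxy)phenyl]methyl}-2,2-dimethylcyclohex-4-ene-1,3-dione F6. C-acylation with 25 (N,N'-dicyclohexylcarbodiimide, 4-(dimethylamino)pyridine) would give 2-butanoyl-3,5-dihydroxy-6-{[4-methoxy-2,6-bis(methoxymethoxy)phenyl]methyl}-4,4-dimethylcyclohexa-2,5-dien-1-one F7. HCl in MeOH would free 2-butanoyl-6-[(2,6-dihydroxy-4-methoxyphenyl)methyl]-3,5-dihydroxy-4,4-dimethylcyclohexa-2,5-dien-1-one F8. Friedel–Crafts butanoylation (butanoyl chloride, TiCl4, CH2Cl2, −20 → 0 °C) at either of the two equivalent free positions of ring B should then give 28; this last step carries its own risk of acid-induced damage at the methylene bridge.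

Step 3. Methanol may add to the carbonyl carbon and open the strained ring, traces of water may hydrolyse the vinylogous ester, and the volatile product may be lost on concentration. The fallback goes through the dione and alkylates on oxygen. It sets out from 7 and returns at 8. Cold dilute aqueous HCl should hydrolyse 7 to cyclobutane-1,3-dione F9, and O-methylation of its acidic enol with trimethylsilyldiazomethane in MeOH/Et2O should give 8.

**Further compounds**

F1 | step 4 | 3-methoxybut-3-en-2-one | COC(=C)C(C)=O
F2 | step 4 | 1,1,1-trifluoro-5-methoxyhex-5-ene-2,4-dione | COC(=C)C(=O)CC(=O)C(F)(F)F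
F3 | step 4 | 1-diazo-3-methoxybut-3-en-2-one | COC(=C)C(=O)C=[N+]=[N-]
F4 | step 9 | 4-[4-methoxy-2,6-bis(methoxymethoxy)phenyl]butan-2-one | COCOc1cc(OC)cc(OCOC)c1CCC(C)=O
F5 | step 9 | methyl 7-[4-methoxy-2,6-bis(methoxymethoxy)phenyl]-2,2-dimethyl-3,5-dioxoheptanoate | COC(=O)C(C)(C)C(=O)CC(=O)CCc1c(OCOC)cc(OC)cc1OCOC
F6 | step 9 | 5-hydroxy-4-{[4-methoxy-2,6-bis(methoxymethoxy)phenyl]methyl}-2,2-dimethylcyclohex-4-ene-1,3-dione | COCOc1cc(OC)cc(OCOC)c1CC2=C(O)CC(=O)C(C)(C)C2=O
F7 | step 9 | 2-butanoyl-3,5-dihydroxy-6-{[4-methoxy-2,6-bis(methoxymethoxy)phenyl]methyl}-4,4-dimethylcyclohexa-2,5-dien-1-one | CCCC(=O)C1=C(O)C(C)(C)C(O)=C(Cc2c(OCOC)cc(OC)cc2OCOC)C1=O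
F8 | step 9 | 2-butanoyl-6-[(2,6-dihydroxy-4-methoxyphenyl)methyl]-3,5-dihydroxy-4,4-dimethylcyclohexa-2,5-dien-1-one | CCCC(=O)C1=C(O)C(C)(C)C(O)=C(Cc2c(O)cc(OC)cc2O)C1=O
F9 | step 3 | cyclobutane-1,3-dione | O=C1CC(=O)C1
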